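Cuts in retrosynthetic order (eudesmane numbering): the C11–O bond of the hydroperoxide (C6=C7 returns to C7=C11), the acetyl–O4 and angeloyl–O3 bonds, the C3–O and C4–O bonds (back to C3=C4), C1–H traded for C1–OH, and finally the ring-fusion bond C5–C10.
Enabling feature: C5–C10 is the only bond common to ring A (C1–C5, C10) and ring B (C5–C10). Once it is cut, the skeleton is the ten-membered ring of germacrone, in which C4=C5 faces C10 across the ring and the C8 ketone and the three-carbon unit on C7 already sit in their final positions.
Forward order: epoxide on C1=C10, rings A and B closed together by the C5–C10 bond, C1 deoxygenated, C3=C4 dihydroxylated, O3 then O4 acylated, singlet oxygen last.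
Stereochemistry: a chiral dioxirane fixes C1 and C10 of the epoxide; anti opening in the chair–chair fold hands this on to C10 (β-methyl) and C5 (α-H); the axial C10 methyl then sends OsO4 to the α face (C3, C4); the Z alkene is bought with angelic acid.

Key step: step 2

Assumption: at 0 °C the mirror-image ring conformers of achiral germacrone interconvert much faster than either is epoxidised, so the chiral oxidant can draw all of the material through one of them.

Step 1
Reactants: 1 germacrone, (1(10)E,4E)-germacra-1(10),4,7(11)-trien-8-one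
Product: 2 (1R,10R)-1,10-epoxygermacra-4E,7(11)-dien-8-one (trans epoxide; C4=C5 and C7=C11 intact)
Conditions: 1,2:4,5-di-O-isopropylidene-β-D-erythro-hexo-2,3-diulo-2,6-pyranose (D-fructose-derived Shi ketone, 30 mol %), KHSO5 (as 2KHSO5·KHSO4·K2SO4, 1.1 equiv), K2CO3, Bu4NHSO4 (cat.), aq Na2B4O7/Na2EDTA buffer (pH 10.5), MeCN–CH2(OMe)2, 0 °C
Reagents that add atoms: potassium peroxymonosulfate, [K+].[O-]S(=O)(=O)OO
Why: Shi asymmetric epoxidation, in which the dioxirane of the D-fructose ketone meets E-trisubstituted alkenes in a spiro transition state that leads to the (R,R)-epoxide; the conjugated tetrasubstituted C7=C11 alkene is too electron-poor to compete, C1=C10 is expected to be the more reactive of the two trisubstituted alkenes in line with the behaviour of germacrone toward peracids, and any 4,5-epoxide is removed by chromatography.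

Step 2
Reactants: 2 (1R,10R)-1,10-epoxygermacra-4E,7(11)-dien-8-one
Product: 3 (1R,5S,10R)-1β-hydroxyeudesma-3,7(11)-dien-8-one (trans-decalin; equatorial 1β-OH; 5α-H; 10β-CH3)
Conditions: BF3·OEt2 (20 mol %), CH2Cl2, −78 → −40 °C; aq NaHCO3 quench
Reagents that add atoms: none
Why: BF3 binds the epoxide oxygen, the C10–O bond stretches at the tertiary carbon, C5 of the C4=C5 alkene (held face to face with C10 in the crossed chair–chair conformer) bonds to C10 from the side opposite the departing oxygen, and the tertiary C4 cation sheds its axial H3 to leave C3=C4. The closest known reaction type is the acid-induced transannular cyclisation of germacra-1(10),4-diene 1,10-epoxides to 1β-hydroxyeudesmanes. The one new bond closes two rings: ring A in the 6-endo mode (both alkene carbons and both epoxide carbons end up inside it) and ring B in the 6-exo mode (C4 and C1 stay outside it). C1 keeps its C–O bond and becomes the equatorial 1β-carbinol, C10 is inverted by the anti opening and so carries a β-methyl, and C5 receives an α-hydrogen because the E alkene can reach C10 only through the chair–chair fold that leads to a trans ring fusion. Chemoselectivity is secured by the substrate, since the conjugated C7=C11 alkene is electron-poor and could reach C10 only through a four-membered ring. The regiochemistry of proton loss is the weaker point: the axial 3α-H is aligned with the empty orbital at C4 and gives the more substituted of the two readily formed alkenes, catalytic acid, low temperature and an early quench guard against drift to the tetrasubstituted C4=C5 alkene, and any exocyclic isomer is removed on AgNO3-impregnated silica.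

Step 3
Reactants: 3 (1R,5S,10R)-1β-hydroxyeudesma-3,7(11)-dien-8-one
Product: 4 O-[(1R,5S,10R)-8-oxoeudesma-3,7(11)-dien-1β-yl] imidazole-1-carbothioate
Conditions: 1,1'-thiocarbonyldiimidazole (2 equiv), 4-(dimethylamino)pyridine (DMAP, 20 mol %), ClCH2CH2Cl, 80 °C
Reagents that add atoms: 1,1'-thiocarbonyldiimidazole, S=C(n1ccnc1)n1ccnc1
Why: Thioacylation of the only hydroxyl group under neutral conditions prepares the Barton–McCombie step and avoids the NaH/CS2/MeI xanthate protocol, whose base would enolise the C8 ketone; no stereocentre is touched.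

Step 4
Reactants: 4 O-[(1R,5S,10R)-8-oxoeudesma-3,7(11)-dien-1β-yl] imidazole-1-carbothioate
Product: 5 (5R,10R)-eudesma-3,7(11)-dien-8-one
Conditions: Bu3SnH (1.5 equiv), 2,2'-azobis(isobutyronitrile) (AIBN, 10 mol %), PhMe, 100 °C
Reagents that add atoms: none
Why: Barton–McCombie deoxygenation, in which the stannyl radical adds to C=S, β-scission releases the secondary C1 radical, and this radical takes hydrogen from Bu3SnH faster than it can attack C3=C4 or C8=O (only three- or four-membered closures are open to it), while C5 and C10 stay untouched.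

Step 5
Reactants: 5 (5R,10R)-eudesma-3,7(11)-dien-8-one
Product: 7 (3R,4S,5R,10R)-3α,4α-dihydroxyeudesm-7(11)-en-8-one, via cyclic osmate ester 6 (not isolated)
Conditions: OsO4 (5 mol %), N-methylmorpholine N-oxide (1.5 equiv), acetone–H2O (4:1), rt
Reagents that add atoms: OsO4, O=[Os](=O)(=O)=O (hands over both oxygens); N-methylmorpholine N-oxide, C[N+]1([O-])CCOCC1, and water, O (net source of the two OH groups)
Why: Upjohn dihydroxylation, in which OsO4 adds suprafacially to the electron-rich trisubstituted C3=C4 alkene and leaves the conjugated tetrasubstituted C7=C11 alkene alone, and the axial C10 methyl shields the β face so that both oxygens arrive from the α face and set C3 (R, axial OH) and C4 (S, equatorial OH, axial β-methyl).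

Step 6
Reactants: 7 (3R,4S,5R,10R)-3α,4α-dihydroxyeudesm-7(11)-en-8-one; 8 angelic acid, (Z)-2-methylbut-2-enoic acid
Product: 10 (3R,4S,5R,10R)-3α-angeloyloxy-4α-hydroxyeudesm-7(11)-en-8-one, via mixed Yamaguchi anhydride 9 (not isolated)
Conditions: 8 (3 equiv), 2,4,6-Cl3C6H2COCl (3 equiv), Et3N (3.3 equiv), PhMe, rt; then 7, 80 °C (no DMAP)
Reagents that add atoms: 2,4,6-trichlorobenzoyl chloride, O=C(Cl)c1c(Cl)cc(Cl)cc1Cl (its aroyl group is found in 9 only, not in 10)
Why: Yamaguchi esterification through the preformed mixed anhydride and without a nucleophilic pyridine catalyst is the established way to transfer an angeloyl group with its Z geometry intact; the alcohol attacks the unhindered angeloyl carbonyl of 9, only the secondary 3α-hydroxyl reacts because the tertiary 4α-hydroxyl is too hindered, and C3 keeps its configuration since its C–O bond is not broken.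

Step 7
Reactants: 10 (3R,4S,5R,10R)-3α-angeloyloxy-4α-hydroxyeudesm-7(11)-en-8-one
Product: 11 (3R,4S,5R,10R)-4α-acetoxy-3α-angeloyloxyeudesm-7(11)-en-8-one
Conditions: Ac2O (10 equiv), Et3N (12 equiv), DMAP (0.5 equiv), CH2Cl2, 40 °C
Reagents that add atoms: acetic anhydride, CC(=O)OC(C)=O
Why: DMAP-catalysed acyl transfer from acetic anhydride (Steglich-type acetylation) is the standard method for tertiary alcohols; the equatorial 4α-hydroxyl is the only one left, the angelate is far less open to Z-to-E isomerisation by DMAP as a bound ester than as an activated acyl donor, and C4 keeps its configuration since its C–O bond is not broken.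

Step 8
Reactants: 11 (3R,4S,5R,10R)-4α-acetoxy-3α-angeloyloxyeudesm-7(11)-en-8-one
Product: 12 (3R,4S,5R,10R)-4α-acetoxy-3α-angeloyloxy-11-hydroperoxyeudesm-6-en-8-one (CNP0225062.1)
Conditions: O2, 5,10,15,20-tetraphenylporphyrin (1 mol %), CH2Cl2, visible light (UV cut-off filter), 0 °C; stopped at consumption of 11, no reductive work-up
Reagents that add atoms: dioxygen, O=O
Why: Schenck ene reaction, in which singlet oxygen attacks enones locked s-cis (as in 2-isopropylidenecyclohexanones) with geminal selectivity, so oxygen bonds to the β-carbon C11 and hydrogen is taken from C6, the alkyl group on the carbon that bears the carbonyl; this moves the alkene to C6=C7 in conjugation with C8=O without making or touching a stereocentre, while the trisubstituted angelate alkene is a much slower ene partner and the low-energy sensitiser cannot isomerise it.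

Compound list
1 | germacrone, (1(10)E,4E)-germacra-1(10),4,7(11)-trien-8-one | C/C1=C\CC(=C(C)C)C(=O)C/C(C)=C/CC1 | starting material
2 | (1R,10R)-1,10-epoxygermacra-4E,7(11)-dien-8-one | C/C1=C\CC(=C(C)C)C(=O)C[C@@]2(C)O[C@@H]2CC1 | intermediate
3 | (1R,5S,10R)-1β-hydroxyeudesma-3,7(11)-dien-8-one | CC1=CC[C@@H](O)[C@]2(C)CC(=O)C(=C(C)C)C[C@@H]12 | intermediate
4 | O-[(1R,5S,10R)-8-oxoeudesma-3,7(11)-dien-1β-yl] imidazole-1-carbothioate | CC1=CC[C@@H](OC(=S)n3ccnc3)[C@]2(C)CC(=O)C(=C(C)C)C[C@@H]12 | intermediate
5 | (5R,10R)-eudesma-3,7(11)-dien-8-one | CC1=CCC[C@]2(C)CC(=O)C(=C(C)C)C[C@@H]12 | intermediate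
6 | cyclic 3α,4α-osmate ester of 5 | O=[Os]1(=O)O[C@@H]2CC[C@]3(C)CC(=O)C(=C(C)C)C[C@H]3[C@]2(C)O1 | intermediate
7 | (3R,4S,5R,10R)-3α,4α-dihydroxyeudesm-7(11)-en-8-one | O[C@@H]1CC[C@]2(C)CC(=O)C(=C(C)C)C[C@H]2[C@]1(C)O | intermediate
8 | angelic acid, (Z)-2-methylbut-2-enoic acid | C/C=C(/C)C(=O)O | starting material
9 | angelic 2,4,6-trichlorobenzoic anhydride | C/C=C(/C)C(=O)OC(=O)c1c(Cl)cc(Cl)cc1Cl | intermediate
10 | (3R,4S,5R,10R)-3α-angeloyloxy-4α-hydroxyeudesm-7(11)-en-8-one | C/C=C(/C)C(=O)O[C@@H]1CC[C@]2(C)CC(=O)C(=C(C)C)C[C@H]2[C@]1(C)O | intermediate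
11 | (3R,4S,5R,10R)-4α-acetoxy-3α-angeloyloxyeudesm-7(11)-en-8-one | C/C=C(/C)C(=O)O[C@@H]1CC[C@]2(C)CC(=O)C(=C(C)C)C[C@H]2[C@]1(C)OC(C)=O | intermediate
12 | (3R,4S,5R,10R)-4α-acetoxy-3α-angeloyloxy-11-hydroperoxyeudesm-6-en-8-one | C/C=C(/C)C(=O)O[C@@H]1CC[C@]2(C)CC(=O)C(C(C)(C)OO)=C[C@H]2[C@]1(C)OC(C)=O | target

Total steps: 8
Longest linear sequence: 8 steps (1 to 12); angelic acid 8 enters in step 6.

Steps most likely to fail

Step 1. The dioxirane may attack C4=C5 as well as C1=C10, may epoxidise twice, or may discriminate poorly between the two mirror-image ring conformers, so that regio- and enantiopurity are lost. The fallback gives up reagent control and resolves instead. It sets out from 1: mCPBA with NaHCO3 in CH2Cl2 at 0 °C should give racemic trans-1,10-epoxygermacrone F1. The conditions of step 2 should turn this into racemic 1β-hydroxyeudesma-3,7(11)-dien-8-one F2. Acylation with (1S)-camphanic chloride (pyridine, DMAP, CH2Cl2) should give two diastereomeric esters, the (1R,5S,10R)-alcohol camphanate F3 and the (1S,5R,10S)-alcohol camphanate F4, to be separated by crystallisation or chromatography. LiOH in aqueous THF should cleave F3 and bring the sequence back to the route at 3.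

Step 2. The C4 cation may lose a proton from C15 or C5 instead of C3. The alkene may also migrate to the tetrasubstituted C4=C5 position on longer acid contact, which would erase the C5 stereocentre. The fallback forms the same C5–C10 bond by a radical path that ends in a single alkene isomer. It sets out from 2: Cp2TiCl (trivalent titanium, made from Cp2TiCl2 and Mn dust in THF, rt) should open the epoxide homolytically to the tertiary C10 radical, which adds to C5 across the ring. The C4 radical is captured by a second titanium centre, and β-hydride elimination toward the methyl group should give only the exocyclic alkene, 1β-hydroxyeudesma-4(15),7(11)-dien-8-one F5. RhCl3·3H2O in refluxing ethanol should then move the alkene inward to the trisubstituted position and return to the route at 3.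

Step 8. The ene reaction of the electron-poor enone may be slow enough for oxygenation of the angelate alkene and decay of the hydroperoxide under prolonged irradiation to compete. Some hydrogen abstraction from the C12/C13 methyl groups may add a regioisomer that is hard to remove at the last stage. The fallback moves the photooxygenation ahead of the acylations and carries the peroxide in masked form.
- It sets out from 7, where C7=C11 is the only alkene, so irradiation can be long and isomers can be separated at a polar stage. The conditions of step 8 should give 3α,4α-dihydroxy-11-hydroperoxyeudesm-6-en-8-one F6.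
- TBSCl and imidazole in DMF at 0 °C should silylate the acidic, unhindered OOH terminus ahead of the axial 3α-hydroxyl and give 11-(tert-butyldimethylsilylperoxy)-3α,4α-dihydroxyeudesm-6-en-8-one F7.
- The acylations of steps 6 and 7 should then give the silyl peroxide 3α-angelate F8 and the silyl peroxide 3α-angelate 4α-acetate F9.
- HF·pyridine in THF at 0 °C should free the hydroperoxide and arrive at 12.

Further compounds
F1 | step 1 | racemic trans-1,10-epoxygermacrone (both enantiomers) | C/C1=C\CC(=C(C)C)C(=O)C[C@@]2(C)O[C@@H]2CC1.C/C1=C\CC(=C(C)C)C(=O)C[C@]2(C)O[C@H]2CC1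
F2 | step 1 | racemic 1β-hydroxyeudesma-3,7(11)-dien-8-one (both enantiomers) | CC1=CC[C@@H](O)[C@]2(C)CC(=O)C(=C(C)C)C[C@@H]12.CC1=CC[C@H](O)[C@@]2(C)CC(=O)C(=C(C)C)C[C@H]12
F3 | step 1 | (1S,4R)-camphanate of (1R,5S,10R)-alcohol 3 | CC1=CC[C@@H](OC(=O)[C@@]34CC[C@@](C)(C(=O)O3)C4(C)C)[C@]2(C)CC(=O)C(=C(C)C)C[C@@H]12
F4 | step 1 | (1S,4R)-camphanate of the (1S,5R,10S)-alcohol | CC1=CC[C@H](OC(=O)[C@@]34CC[C@@](C)(C(=O)O3)C4(C)C)[C@@]2(C)CC(=O)C(=C(C)C)C[C@H]12
F5 | step 2 | (1R,5S,10R)-1β-hydroxyeudesma-4(15),7(11)-dien-8-one | C=C1CC[C@@H](O)[C@]2(C)CC(=O)C(=C(C)C)C[C@@H]12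
F6 | step 8 | 3α,4α-dihydroxy-11-hydroperoxyeudesm-6-en-8-one | O[C@@H]1CC[C@]2(C)CC(=O)C(C(C)(C)OO)=C[C@H]2[C@]1(C)O
F7 | step 8 | 11-(tert-butyldimethylsilylperoxy)-3α,4α-dihydroxyeudesm-6-en-8-one | O[C@@H]1CC[C@]2(C)CC(=O)C(C(C)(C)OO[Si](C)(C)C(C)(C)C)=C[C@H]2[C@]1(C)O
F8 | step 8 | 3α-angeloyloxy-11-(tert-butyldimethylsilylperoxy)-4α-hydroxyeudesm-6-en-8-one | C/C=C(/C)C(=O)O[C@@H]1CC[C@]2(C)CC(=O)C(C(C)(C)OO[Si](C)(C)C(C)(C)C)=C[C@H]2[C@]1(C)O
F9 | step 8 | 4α-acetoxy-3α-angeloyloxy-11-(tert-butyldimethylsilylperoxy)eudesm-6-en-8-one | C/C=C(/C)C(=O)O[C@@H]1CC[C@]2(C)CC(=O)C(C(C)(C)OO[Si](C)(C)C(C)(C)C)=C[C@H]2[C@]1(C)OC(C)=O
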